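**Plan**
Retrosynthesis: the three esters come off (C7 acetate last, then C9 senecioate and C14 angelate), the C13 methyl is traced to an acyl group on C10, the cyclohexenone is cut at C2=C3 (aldol) to a cis-1,3-diacetylcyclobutane, and the seven-membered ring is cut at C5–C6 and C9–C10.
Enabling feature: C5 and C10 are the 1,3-carbons of the cyclobutane C4–C5–C11–C10, i.e. the bridgeheads of a bicyclo[1.1.0]butane whose central σ-bond is a two-electron partner; the bridge C6–C7–C8–C9 with its C7/C9 oxygens, C15 methyl and C14 carbon is C3–C4–C5–C6 (plus C2=O) of a 4-oxy-3-methyl-2-pyrone.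
Forward: double carbene addition to an orthopropiolate gives a 2,4-diacetyl bicyclobutane (fragment 1); a β-keto ester dianion gives the pyrone (fragment 2); their Lewis acid formal [4π+2σ] union builds the bicyclo[4.1.1]octane with a C14→O9 lactone bridge; an aldol condensation then closes the cyclohexenone; reductions and three esterifications finish.
Stereochemistry: the lactone ring ties C6 to C9 (cis); inversion at both bicyclobutane bridgeheads puts the new bridge anti to the exo acetyl groups (C4, C11); an oxazolidinone auxiliary allows separation for absolute configuration; a chiral primary amine directs the aldol; hydride attack anti to the cyclobutane sets C7.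

Key step: step 10

Locants are longipinane numbers of the target: C1 ring C=O, C2=C3 (C12 methyl on C3), C4 and C11 cyclobutane CH next to C3 and C1, C5 cyclobutane CH, C6 (C14 = CH2O, C15 = CH3), C7 (OAc), C8, C9 (OSen), C10 (C13 methyl).
Assumption: the amine catalyst of step 11 is taken to use the C11 acetyl group as enamine donor; if the sense proves opposite, its quinidine-derived pseudo-enantiomer is used instead.

Step 1
Reactants: 1 3,3,3-triethoxyprop-1-yne; 2 ethyl diazoacetate
Product: 3 ethyl 2-(triethoxymethyl)cycloprop-2-ene-1-carboxylate (racemic)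
Conditions: Rh2(OAc)4 (1 mol %), excess 1, CH2Cl2, rt, slow addition of 2
Reagents that add atoms: none
Why: Rh-carbenoid [2+1] cyclopropenation of a terminal alkyne with a diazoacetate is a standard reaction, the orthoester (a masked carboxyl) keeps the alkyne electron-rich enough for the electrophilic carbenoid, and the single stereocentre formed is racemic and is absorbed into a meso bicyclobutane in step 2.

Step 2
Reactants: 3 ethyl 2-(triethoxymethyl)cycloprop-2-ene-1-carboxylate; 2 ethyl diazoacetate
Product: 4 diethyl exo,exo-1-(triethoxymethyl)bicyclo[1.1.0]butane-2,4-dicarboxylate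
Conditions: Rh2(OAc)4 (1 mol %), CH2Cl2, 0 °C → rt, slow addition of 2
Reagents that add atoms: none
Why: Carbenoid cyclopropanation of the strained cyclopropene π-bond is the classical double carbene-addition route from alkynes to bicyclo[1.1.0]butane-2,4-dicarboxylates; the carbenoid approaches anti to the existing ester and keeps its own ester outside, so both esters should end exo and the product is achiral.

Step 3
Reactants: 4 diethyl exo,exo-1-(triethoxymethyl)bicyclo[1.1.0]butane-2,4-dicarboxylate
Product: 5 exo,exo-N2,N4-dimethoxy-N2,N4-dimethyl-1-(triethoxymethyl)bicyclo[1.1.0]butane-2,4-dicarboxamide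
Conditions: MeNH(OMe)·HCl, i-PrMgCl, THF, −20 → 0 °C
Reagents that add atoms: N,O-dimethylhydroxylamine hydrochloride, CNOC.Cl
Why: Weinreb amide formation from esters with the chloromagnesium amide of N,O-dimethylhydroxylamine, in which the orthoester is inert and the bicyclobutane, lacking a bridgehead acceptor at this stage, is not opened by the basic reagent.

Step 4
Reactants: 5 exo,exo-bis(Weinreb amide) orthoester
Product: 7 ethyl exo,exo-2,4-diacetylbicyclo[1.1.0]butane-1-carboxylate, via diketone orthoester 6 (not isolated)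
Conditions: MeMgBr, THF, 0 °C; then 10 % aq. citric acid, THF, 0 °C
Reagents that add atoms: methylmagnesium bromide, C[Mg]Br; water, O
Why: Weinreb ketone synthesis (the chelated tetrahedral adducts stop at the ketone stage) followed by mild acid hydrolysis of the orthoester to the ethyl ester, which unveils the bridgehead acceptor only after the organometallic steps.

Step 5
Reactants: 7 ethyl exo,exo-2,4-diacetylbicyclo[1.1.0]butane-1-carboxylate
Product: 8 exo,exo-2,4-diacetylbicyclo[1.1.0]butane-1-carboxylic acid
Conditions: LiOH·H2O, THF/H2O, 0 °C; then cold 1 M HCl to pH 4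
Reagents that add atoms: lithium hydroxide, [Li+].[OH-]
Why: Simple saponification of the bridgehead ester at low temperature, the usual access to bicyclobutane-1-carboxylic acids, with brief cold acidification to spare the strained core.

Step 6
Reactants: 8 exo,exo-2,4-diacetylbicyclo[1.1.0]butane-1-carboxylic acid; 9 (S)-4-benzyloxazolidin-2-one
Product: 10 (S)-4-benzyl-3-[(exo,exo-2,4-diacetylbicyclo[1.1.0]butan-1-yl)carbonyl]oxazolidin-2-one
Conditions: EDC·HCl, DMAP, CH2Cl2, 0 °C → rt
Reagents that add atoms: none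
Why: Carbodiimide/DMAP N-acylation of the oxazolidinone gives an imide that serves as a two-point Lewis acid binding site for step 10, as a resolving handle and as an acyl group that borohydride can later reduce in the presence of a lactone.

Step 7
Reactants: 11 methyl 2-methyl-3-oxobutanoate; 12 methyl formate
Product: 13 methyl 2-methyl-3,5-dioxopentanoate (as its 5-enol)
Conditions: NaH, THF, 0 °C; n-BuLi, −10 °C; 12, −78 → 0 °C; aq. HCl
Reagents that add atoms: none
Why: Acylation of the β-keto ester dianion at its terminal (γ) carbon by a formate ester (dianion Claisen condensation) delivers the 3,5-dicarbonyl ester as its enol.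

Step 8
Reactants: 13 methyl 2-methyl-3,5-dioxopentanoate
Product: 14 4-hydroxy-3-methyl-2H-pyran-2-one
Conditions: p-TsOH·H2O (cat.), toluene, 90 °C, removal of MeOH
Reagents that add atoms: none
Why: Acid-catalysed enol lactonisation of a 3,5-dioxo ester with loss of methanol, the usual route to 4-hydroxy-2-pyrones.

Step 9
Reactants: 14 4-hydroxy-3-methyl-2H-pyran-2-one
Product: 15 3-methyl-4-(triisopropylsilyloxy)-2H-pyran-2-one
Conditions: TIPSOTf, Et3N, CH2Cl2, 0 °C
Reagents that add atoms: triisopropylsilyl trifluoromethanesulfonate, CC(C)[Si](OS(=O)(=O)C(F)(F)F)(C(C)C)C(C)C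
Why: O-Silylation of the vinylogous acid at O4 with a silyl triflate gives the 4-silyloxy-2-pyrone, a cyclic silyl dienol ether.

Step 10
Reactants: 10 bicyclobutane imide; 15 3-methyl-4-(triisopropylsilyloxy)-2H-pyran-2-one
Product: 16 13-[(S)-4-benzyl-2-oxooxazolidin-3-yl]-13-oxo-7-(triisopropylsilyloxy)-2,3-secolongipin-7-ene-1,3-dione 14,9-olide (acetyl groups on C4 and C11 cis to each other and anti to the C6–C9 bridge)
Conditions: Sc(OTf)3 (10 mol %), 4 Å molecular sieves, CH2Cl2, −40 → 0 °C; aq. NaHCO3; the diastereomer with the opposite bridge sense is removed by chromatography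
Reagents that add atoms: none
Why: Proposed new method: Sc(OTf)3 chelates the two imide carbonyls of 10 and polarises the central C5–C10 σ-bond, so that the silyl dienol ether carbon of 15 (pyrone C3, becoming C6) opens it by back-side attack at the hydrogen-bearing bridgehead C5, giving a scandium imide enolate at C10 and a silyloxocarbenium-activated 2H-pyran-2,4-dione in which pyrone C6 (becoming C9) is the β-carbon of an enone; the enolate adds to it and the C7=C8 silyl enol ether remains. The closest known reaction is the Lewis acid-catalysed formal [4π+2σ] cycloaddition of acyl bicyclo[1.1.0]butanes with silyl dienol ethers to bicyclo[4.1.1]octanes, here extended to a cyclic vinylogous-ester diene (a 4-silyloxy-2-pyrone) and to a 2,4-disubstituted bicyclobutane without an aryl group at the attacked bridgehead. The first bond is an intermolecular strain-release Mukaiyama–Michael step, the second closes the cycloheptane ring C5–C6–C7–C8–C9–C10–C4 by a 7-endo-trig Mukaiyama–Michael addition, which at the same time makes the 2-oxabicyclo[3.2.2] lactone cage. C5 and C10 react with inversion, so the new bridge lies on the former concave face and the exo acetyl groups on C4 and C11 end cis to each other and anti to it; C6 and C9 are tied cis by the pyranone ring because both bonds form on one of its faces; the remote auxiliary is not relied on for the absolute sense, so both auxiliary diastereomers are expected and the one drawn is isolated. The step needs alkylation at pyrone C3 rather than at O4 or at the pyrone 5-position, cleavage of the central rather than a lateral bicyclobutane bond, and cyclisation rather than protonation of the enolate; these are addressed by the 3-methyl group (no re-aromatisation, so the dearomatised enone must accept the enolate), by two-point activation of the bridgehead imide only, and by the silyl ether, which leaves no proton available.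

Step 11
Reactants: 16 seco-dione lactone
Product: 17 13-[(S)-4-benzyl-2-oxooxazolidin-3-yl]-1,13-dioxo-7-(triisopropylsilyloxy)longipina-2,7-dien-14,9-olide
Conditions: 9-amino-9-deoxy-epi-quinine (20 mol %), AcOH (40 mol %), toluene, rt
Reagents that add atoms: none
Why: Primary-amine (enamine) catalysed intramolecular aldol condensation of a 1,5-diketone, the reaction type established for the desymmetrisation of 4-substituted heptane-2,6-diones; the two acetyl groups are held cis-1,3 on the cyclobutane, the cinchona amine selects the C11 acetyl as enamine donor (C2) and the C4 acetyl as acceptor (C3), and loss of water gives the C2=C3 enone without a new stereocentre.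

Step 12
Reactants: 17 dienone lactone imide
Product: 19 1,7,13-trihydroxylongipin-2-en-14,9-olide (1-OH cis to C10, 7-OH trans to O9), via C7 ketone 18 (not isolated)
Conditions: HF·pyridine, THF, 0 °C; then NaBH4, CeCl3·7H2O, THF/MeOH, −40 °C; then H2O, NaBH4, 0 °C → rt
Reagents that add atoms: none
Why: Protodesilylation of the silyl enol ether followed by Luche-type borohydride reduction, in which hydride reaches the C7 ketone from the open face between the lactone and the C7–C8 bridge (the other face is screened by the syn hydrogen on cyclobutane carbon C4) to give the 7-alcohol trans to O9, reduces the enone carbonyl 1,2 from the face remote from the C10 substituent (a centre re-oxidised in step 19), and cleaves the N-acyloxazolidinone reductively to the primary C13 alcohol with release of the auxiliary.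

Step 13
Reactants: 19 triol lactone
Product: 20 1,7-dihydroxy-13-(2,4,6-triisopropylbenzenesulfonyloxy)longipin-2-en-14,9-olide
Conditions: 2,4,6-triisopropylbenzenesulfonyl chloride, pyridine, DMAP (cat.), CH2Cl2, 0 °C → rt
Reagents that add atoms: 2,4,6-triisopropylbenzenesulfonyl chloride, CC(C)c1cc(C(C)C)c(S(=O)(=O)Cl)c(C(C)C)c1
Why: Selective sulfonylation of the only primary alcohol by a sterically demanding arenesulfonyl chloride, whose hindered sulfur also disfavours attack at sulfur in step 15.

Step 14
Reactants: 20 diol sulfonate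
Product: 21 1,7-bis(tert-butyldimethylsilyloxy)-13-(2,4,6-triisopropylbenzenesulfonyloxy)longipin-2-en-14,9-olide
Conditions: TBSOTf, 2,6-lutidine, CH2Cl2, 0 °C
Reagents that add atoms: tert-butyldimethylsilyl trifluoromethanesulfonate, CC(C)(C)[Si](C)(C)OS(=O)(=O)C(F)(F)F
Why: Silyl triflate silylation protects both secondary alcohols (the allylic C1 and the hindered C7), which keeps O7 distinct from O9 and O14 once the lactone is opened.

Step 15
Reactants: 21 bis(silyl ether) sulfonate lactone
Product: 22 1,7-bis(tert-butyldimethylsilyloxy)longipin-2-ene-9,14-diol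
Conditions: LiEt3BH (excess), THF, 0 → 65 °C; NaOH/H2O2 work-up
Reagents that add atoms: none
Why: LiEt3BH delivers hydride in an SN2 displacement of the neopentyl arenesulfonate, turning C13 into the methyl group, and reduces the lactone to the 9,14-diol, while silyl ethers and the isolated alkene are inert.

Step 16
Reactants: 22 9,14-diol; 23 angelic acid ((Z)-2-methylbut-2-enoic acid)
Product: 24 14-angeloyloxy-1,7-bis(tert-butyldimethylsilyloxy)longipin-2-en-9-ol
Conditions: 23, 2,4,6-trichlorobenzoyl chloride, Et3N, toluene, rt; then 22, 80 °C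
Reagents that add atoms: none
Why: Yamaguchi-type mixed anhydride esterification of angelic acid acylates the primary C14 alcohol in preference to the hindered secondary C9 alcohol and is the standard protocol for keeping the Z geometry of the angelate.

Step 17
Reactants: 24 mono-angelate; 25 3-methylbut-2-enoyl chloride
Product: 26 14-angeloyloxy-1,7-bis(tert-butyldimethylsilyloxy)-9-senecioyloxylongipin-2-ene
Conditions: 25, pyridine, DMAP (cat.), CH2Cl2, 0 → 40 °C
Reagents that add atoms: none
Why: DMAP-catalysed acylation of the remaining hindered secondary alcohol with the acid chloride, pyridine being too weak a base to deconjugate the senecioyl group.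

Step 18
Reactants: 26 diester bis(silyl ether)
Product: 27 14-angeloyloxy-9-senecioyloxylongipin-2-ene-1,7-diol
Conditions: HF·pyridine, pyridine, THF, 0 °C → rt
Reagents that add atoms: none
Why: Buffered fluoride cleavage of both silyl ethers under conditions that neither migrate nor isomerise the unsaturated esters.

Step 19
Reactants: 27 1,7-diol diester
Product: 28 14-angeloyloxy-7-hydroxy-9-senecioyloxylongipin-2-en-1-one
Conditions: activated MnO2, CH2Cl2, rt
Reagents that add atoms: none
Why: MnO2 oxidises only the allylic C1 alcohol, restoring the enone and removing the temporary C1 stereocentre, and leaves the saturated C7 alcohol untouched.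

Step 20
Reactants: 28 hydroxy enone diester
Product: 29 7-acetoxy-14-angeloyloxy-9-senecioyloxylongipin-2-en-1-one (target)
Conditions: Ac2O, pyridine, DMAP (cat.), CH2Cl2, 0 °C → rt
Reagents that add atoms: acetic anhydride, CC(=O)OC(C)=O
Why: DMAP-catalysed acetylation of the last free secondary alcohol completes the target.

**Compound list**
1 | 3,3,3-triethoxyprop-1-yne | C#CC(OCC)(OCC)OCC | starting material
2 | ethyl diazoacetate | CCOC(=O)C=[N+]=[N-] | starting material
3 | ethyl 2-(triethoxymethyl)cycloprop-2-ene-1-carboxylate (racemic) | CCOC(=O)C1C=C1C(OCC)(OCC)OCC | intermediate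
4 | diethyl exo,exo-1-(triethoxymethyl)bicyclo[1.1.0]butane-2,4-dicarboxylate | CCOC(=O)[C@H]1[C@@H]2[C@@H](C(=O)OCC)[C@]12C(OCC)(OCC)OCC | intermediate
5 | exo,exo-N2,N4-dimethoxy-N2,N4-dimethyl-1-(triethoxymethyl)bicyclo[1.1.0]butane-2,4-dicarboxamide | CON(C)C(=O)[C@H]1[C@@H]2[C@@H](C(=O)N(C)OC)[C@]12C(OCC)(OCC)OCC | intermediate
6 | exo,exo-2,4-diacetyl-1-(triethoxymethyl)bicyclo[1.1.0]butane (not isolated) | CC(=O)[C@H]1[C@@H]2[C@@H](C(C)=O)[C@]12C(OCC)(OCC)OCC | intermediate
7 | ethyl exo,exo-2,4-diacetylbicyclo[1.1.0]butane-1-carboxylate | CC(=O)[C@H]1[C@@H]2[C@@H](C(C)=O)[C@]12C(=O)OCC | intermediate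
8 | exo,exo-2,4-diacetylbicyclo[1.1.0]butane-1-carboxylic acid | CC(=O)[C@H]1[C@@H]2[C@@H](C(C)=O)[C@]12C(=O)O | intermediate
9 | (S)-4-benzyloxazolidin-2-one | O=C1N[C@@H](Cc2ccccc2)CO1 | starting material
10 | (S)-4-benzyl-3-[(exo,exo-2,4-diacetylbicyclo[1.1.0]butan-1-yl)carbonyl]oxazolidin-2-one | CC(=O)[C@H]1[C@@H]2[C@@H](C(C)=O)[C@]12C(=O)N3C(=O)OC[C@@H]3Cc4ccccc4 | intermediate
11 | methyl 2-methyl-3-oxobutanoate | COC(=O)C(C)C(C)=O | starting material
12 | methyl formate | COC=O | starting material
13 | methyl 2-methyl-3,5-dioxopentanoate (5-enol) | COC(=O)C(C)C(=O)CC=O | intermediate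
14 | 4-hydroxy-3-methyl-2H-pyran-2-one | CC1=C(O)C=COC1=O | intermediate
15 | 3-methyl-4-(triisopropylsilyloxy)-2H-pyran-2-one | CC1=C(O[Si](C(C)C)(C(C)C)C(C)C)C=COC1=O | intermediate
16 | 13-[(S)-4-benzyl-2-oxooxazolidin-3-yl]-13-oxo-7-(triisopropylsilyloxy)-2,3-secolongipin-7-ene-1,3-dione 14,9-olide | O=C4[C@]1(C)[C@@H]2[C@@H](C(C)=O)[C@]([C@H]2C(C)=O)(C(=O)N5C(=O)OC[C@@H]5Cc6ccccc6)[C@H](O4)C=C1O[Si](C(C)C)(C(C)C)C(C)C | intermediate
17 | 13-[(S)-4-benzyl-2-oxooxazolidin-3-yl]-1,13-dioxo-7-(triisopropylsilyloxy)longipina-2,7-dien-14,9-olide | O=C4[C@]1(C)[C@@H]2[C@H]3C(=O)C=C(C)[C@@H]2[C@@]3(C(=O)N5C(=O)OC[C@@H]5Cc6ccccc6)[C@H](O4)C=C1O[Si](C(C)C)(C(C)C)C(C)C | intermediate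
18 | 13-[(S)-4-benzyl-2-oxooxazolidin-3-yl]-1,7,13-trioxolongipin-2-en-14,9-olide (not isolated) | O=C4[C@]1(C)[C@@H]2[C@H]3C(=O)C=C(C)[C@@H]2[C@@]3(C(=O)N5C(=O)OC[C@@H]5Cc6ccccc6)[C@H](O4)CC1=O | intermediate
19 | 1,7,13-trihydroxylongipin-2-en-14,9-olide | O=C4[C@]1(C)[C@@H]2[C@H]3[C@H](O)C=C(C)[C@@H]2[C@@]3(CO)[C@H](O4)C[C@H]1O | intermediate
20 | 1,7-dihydroxy-13-(2,4,6-triisopropylbenzenesulfonyloxy)longipin-2-en-14,9-olide | O=C4[C@]1(C)[C@@H]2[C@H]3[C@H](O)C=C(C)[C@@H]2[C@@]3(COS(=O)(=O)c5c(C(C)C)cc(C(C)C)cc5C(C)C)[C@H](O4)C[C@H]1O | intermediate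
21 | 1,7-bis(tert-butyldimethylsilyloxy)-13-(2,4,6-triisopropylbenzenesulfonyloxy)longipin-2-en-14,9-olide | O=C4[C@]1(C)[C@@H]2[C@H]3[C@H](O[Si](C)(C)C(C)(C)C)C=C(C)[C@@H]2[C@@]3(COS(=O)(=O)c5c(C(C)C)cc(C(C)C)cc5C(C)C)[C@H](O4)C[C@H]1O[Si](C)(C)C(C)(C)C | intermediate
22 | 1,7-bis(tert-butyldimethylsilyloxy)longipin-2-ene-9,14-diol | OC[C@]1(C)[C@@H]2[C@H]3[C@H](O[Si](C)(C)C(C)(C)C)C=C(C)[C@@H]2[C@@]3(C)[C@H](O)C[C@H]1O[Si](C)(C)C(C)(C)C | intermediate
23 | angelic acid | C/C=C(/C)C(=O)O | starting material
24 | 14-angeloyloxy-1,7-bis(tert-butyldimethylsilyloxy)longipin-2-en-9-ol | C/C=C(/C)C(=O)OC[C@]1(C)[C@@H]2[C@H]3[C@H](O[Si](C)(C)C(C)(C)C)C=C(C)[C@@H]2[C@@]3(C)[C@H](O)C[C@H]1O[Si](C)(C)C(C)(C)C | intermediate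
25 | 3-methylbut-2-enoyl chloride | CC(C)=CC(=O)Cl | starting material
26 | 14-angeloyloxy-1,7-bis(tert-butyldimethylsilyloxy)-9-senecioyloxylongipin-2-ene | C/C=C(/C)C(=O)OC[C@]1(C)[C@@H]2[C@H]3[C@H](O[Si](C)(C)C(C)(C)C)C=C(C)[C@@H]2[C@@]3(C)[C@H](OC(=O)C=C(C)C)C[C@H]1O[Si](C)(C)C(C)(C)C | intermediate
27 | 14-angeloyloxy-9-senecioyloxylongipin-2-ene-1,7-diol | C/C=C(/C)C(=O)OC[C@]1(C)[C@@H]2[C@H]3[C@H](O)C=C(C)[C@@H]2[C@@]3(C)[C@H](OC(=O)C=C(C)C)C[C@H]1O | intermediate
28 | 14-angeloyloxy-7-hydroxy-9-senecioyloxylongipin-2-en-1-one | C/C=C(/C)C(=O)OC[C@]1(C)[C@@H]2[C@H]3C(=O)C=C(C)[C@@H]2[C@@]3(C)[C@H](OC(=O)C=C(C)C)C[C@H]1O | intermediate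
29 | 7-acetoxy-14-angeloyloxy-9-senecioyloxylongipin-2-en-1-one (CNP0179010.1) | C/C=C(/C)C(=O)OC[C@]1(C)[C@@H]2[C@H]3C(=O)C=C(C)[C@@H]2[C@@]3(C)[C@H](OC(=O)C=C(C)C)C[C@H]1OC(C)=O | target

Total steps: 20. Longest linear sequence: 17 steps (steps 1–6 and 10–20).

**Steps most likely to fail**

Step 10 (Proposed new method). What may go wrong: loss of the enolate by protonation or silyl transfer before the second bond forms, competing O-alkylation or lateral-bond cleavage of the bicyclobutane, and absence of facial control between the two bridge senses. Fallback (sets out from 10 and 14, returns at 16): the two bonds are made one after the other by known reaction types. Bi(OTf)3-catalysed hydroalkylation of 10 with the free hydroxypyrone 14 as carbon pronucleophile (CH2Cl2, rt) gives the ring-opened 3-cyclobutylpyran-2,4-dione F1. DBU (THF, 0 °C) then closes the seven-membered ring by intramolecular Michael addition of the imide enolate to the pyranone enone, giving keto lactone F2. TIPSOTf and Et3N convert F2 into 16 after separation of the auxiliary diastereomers.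

Step 11. What may go wrong: insufficient discrimination between the two acetyl groups, acyl transfer from the imide to the enamine, and loss of the silyl enol ether followed by β-elimination of the lactone oxygen. Fallback (sets out from 16, returns at 17): stoichiometric, stepwise enolate chemistry replaces enamine catalysis. Group-selective deprotonation with C2-symmetric lithium bis(1-phenylethyl)amide, used as whichever enantiomer delivers F3, in the presence of TMSCl (THF, −100 °C) gives the mono trimethylsilyl enol ether F3 of the C11 acetyl group. TiCl4 (CH2Cl2, −78 °C) effects intramolecular Mukaiyama aldol addition to the β-hydroxy ketone F4. Camphorsulfonic acid (cat., CH2Cl2) dehydrates F4 to 17.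

Step 15. What may go wrong: attack of hydride at sulfur, or no displacement at all at the neopentyl carbon, so that the alcohol is returned. Fallback (sets out from 19, returns at 22): the methyl group is made by deoxygenation of an aldehyde instead of SN2 displacement. TBSOTf and 2,6-lutidine give tris(silyl ether) F5. HF·pyridine at 0 °C frees only the primary alcohol F6. Dess–Martin periodinane gives aldehyde F7. TsNHNH2 gives tosylhydrazone F8. Catecholborane, then NaOAc·3H2O at reflux, gives the 13-methyl lactone F9. LiEt3BH reduces the lactone of F9 to 22.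

**Further compounds**
F1 | step 10 | (S)-4-benzyl-3-{[2,4-diacetyl-3-(3-methyl-2,4-dioxo-3,4-dihydro-2H-pyran-3-yl)cyclobutyl]carbonyl}oxazolidin-2-one | O=C4OC=CC(=O)[C@@]4(C)[C@@H]2[C@@H](C(C)=O)[C@H]([C@H]2C(C)=O)C(=O)N5C(=O)OC[C@@H]5Cc6ccccc6
F2 | step 10 | 13-[(S)-4-benzyl-2-oxooxazolidin-3-yl]-7,13-dioxo-2,3-secolongipinane-1,3-dione 14,9-olide | O=C4[C@]1(C)[C@@H]2[C@@H](C(C)=O)[C@]([C@H]2C(C)=O)(C(=O)N5C(=O)OC[C@@H]5Cc6ccccc6)[C@H](O4)CC1=O
F3 | step 11 | mono trimethylsilyl enol ether of 16 at the C11 acetyl group | O=C4[C@]1(C)[C@@H]2[C@@H](C(=C)O[Si](C)(C)C)[C@]([C@H]2C(C)=O)(C(=O)N5C(=O)OC[C@@H]5Cc6ccccc6)[C@H](O4)C=C1O[Si](C(C)C)(C(C)C)C(C)C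
F4 | step 11 | 3-hydroxy-2,3-dihydro derivative of 17 (either configuration at C3) | O=C4[C@]1(C)[C@@H]2[C@H]3C(=O)CC(C)(O)[C@@H]2[C@@]3(C(=O)N5C(=O)OC[C@@H]5Cc6ccccc6)[C@H](O4)C=C1O[Si](C(C)C)(C(C)C)C(C)C
F5 | step 15 | 1,7,13-tris(tert-butyldimethylsilyloxy)longipin-2-en-14,9-olide | O=C4[C@]1(C)[C@@H]2[C@H]3[C@H](O[Si](C)(C)C(C)(C)C)C=C(C)[C@@H]2[C@@]3(CO[Si](C)(C)C(C)(C)C)[C@H](O4)C[C@H]1O[Si](C)(C)C(C)(C)C
F6 | step 15 | 1,7-bis(tert-butyldimethylsilyloxy)-13-hydroxylongipin-2-en-14,9-olide | O=C4[C@]1(C)[C@@H]2[C@H]3[C@H](O[Si](C)(C)C(C)(C)C)C=C(C)[C@@H]2[C@@]3(CO)[C@H](O4)C[C@H]1O[Si](C)(C)C(C)(C)C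
F7 | step 15 | 1,7-bis(tert-butyldimethylsilyloxy)-13-oxolongipin-2-en-14,9-olide | O=C4[C@]1(C)[C@@H]2[C@H]3[C@H](O[Si](C)(C)C(C)(C)C)C=C(C)[C@@H]2[C@@]3(C=O)[C@H](O4)C[C@H]1O[Si](C)(C)C(C)(C)C
F8 | step 15 | 13-tosylhydrazone of F7 | O=C4[C@]1(C)[C@@H]2[C@H]3[C@H](O[Si](C)(C)C(C)(C)C)C=C(C)[C@@H]2[C@@]3(C=NNS(=O)(=O)c5ccc(C)cc5)[C@H](O4)C[C@H]1O[Si](C)(C)C(C)(C)C
F9 | step 15 | 1,7-bis(tert-butyldimethylsilyloxy)longipin-2-en-14,9-olide | O=C4[C@]1(C)[C@@H]2[C@H]3[C@H](O[Si](C)(C)C(C)(C)C)C=C(C)[C@@H]2[C@@]3(C)[C@H](O4)C[C@H]1O[Si](C)(C)C(C)(C)C
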